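All runs come from a simulation for substances that don't exist; noise was put on by code.

The ratio of [electrophile] at 120 min to [electrophile] at 50.0 min reads 0.875 in the amber run and 0.876 in the blue run, though blue was charged with twice the free base. So after the early burst I read a pseudo-first-order decay, and I carry its constant.

in all of them: electrophile 0.073 M; protonated nucleophile 0.0876 M
- amber: free base 0.020 M; run made earlier
- blue: free base 0.041 M; run made earlier
- Thursday's: free base 0.0330 M; time 3.0 h
- Tuesday's: free base 0.0220 M; time 3.0 h
- Wednesday's: free base 0.0490 M; time 3.0 h

- amber (time / min: electrophile / %, target / %): 6.00: 96.0, 3.2; 20.0: 91.4, 8.5; 40.0: 85.4, 10.1; 50.0: 83.2, 11.9; 80.0: 80.0, 12.8; 90.0: 77.9, 14.1; 120: 72.8, 14.8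
- blue (time / min: electrophile / %, target / %): 10.0: 89.3, 9.2; 15.0: 85.6, 13.7; 25.0: 80.4, 16.3; 40.0: 75.8, 17.9; 50.0: 73.2, 18.6; 80.0: 68.4, 18.8; 120: 64.1, 19.2

(standard deviation of a reading: 0.5 percentage points)

1. part of the electrophile that has reacted at the end, Thursday's
2. part of the electrophile that has reacted at the end, Tuesday's
3. part of the electrophile that has reacted at the end, Wednesday's
4. what raising the concentration of free base from its lowest to its highest value here does to the part of the electrophile that has reacted (changes below 5 percentage points count as none) (no change / it falls / it rises)

- what was read earlier has a scatter of 0.5 percentage points, one standard deviation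
- on the list of suspects stand: electrophile + nucleophile -> acid set free + target; nucleophile + acid set free <-> protonated nucleophile; acid set free + free base <-> salt of the base; target <-> isomer of the product; target -> over-reaction product; acid set free -> by-product carried off

The creep constant, the fraction of the remaining electrophile lost per minute late in a run, is read from both windows:

amber: 0.00191 /min
blue: 0.00190 /min
mean: 0.00190 /min

From the last reading to 3.0 h, I let the electrophile keep this factor:

0.892

Blue stands lower than amber at the last reading, and Thursday's free base lies between their charges. That gives me an estimated bracket for Thursday's: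

from below, amber carried forward: 35.1% reacted
from above, blue carried forward: 42.8% reacted

To tighten it, I run a straight line in free base through the two last readings before applying the factor:

Tuesday's: 35.8%
Thursday's: 39.9%
Wednesday's, beyond blue: 45.8%

So I expect a rise of 10 percentage points.

The forecast calls the creep “nearly independent of base” and gives 35.5% for Tuesday's, 39.5% for Thursday's and 44.5% for Wednesday's; on the trend it says: it rises. Its Thursday's value, given with a range of 36% to 44%, sits inside my bracket, and its Wednesday's value lies below mine.

The flasks give 35.8% for Tuesday's, 40.3% for Thursday's and 47.3% for Wednesday's; the trend: it rises, by 11 points.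

    electrophile + nucleophile → acid set free + target (k = 0.360 /M/min)
    nucleophile + acid set free ⇌ protonated nucleophile, settled at all times (K = 38000 /M)
    acid set free + free base ⇌ salt of the base, settled at all times (K = 3.40 × 10⁶ /M)
    target ⇌ isomer of the product (K = 1.70, k = 0.0120 /min)
    target → over-reaction product (k = 1.60 × 10⁻⁵ /min)
    acid set free → by-product carried off (k = 0.730 /min)

Thursday's electrophile stands at 71.6% after 1.50 h, and the creep constant carries that to 60.3% at the end, against 59.7% in the flask. Wednesday's answer has moved by 5 points at 0.0601 M of free base, the other amounts and the time held, past the forecast's top of 50%. The neighbour, Thursday's with 0.044 M of electrophile, has 0.750 equiv of free base. Extending the line in equivalents beyond blue and applying the same factor gives 47.9% reacted, and the neighbour gives 52.3%, with [nucleophile] at 0.00827 M against 0.00565 M in Thursday's.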